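The runs were computed with made-up constants, and the scatter is random.

Start from slowness: substrate is fed over 40 min, and the earlier runs still hold between 42% and 55% of it unreacted when the feed ends, so reckon the fraction left and not the fraction made.

| flask | substrate | reagent | free catalyst | remark | time |
|---|---|---|---|---|---|
| north-east | 20 mM (fed, over 40 min) | 24 mM | 13 µM | run made earlier |  |
| south-east | 20 mM (fed, over 40 min) | 24 mM | 30 µM | run made earlier |  |
| north | 30 mM (fed, over 40 min) | 24 mM | 20 µM | run made earlier |  |
| flask | 20 mM (fed, over 40 min) | 24.0 mM | 20 µM |  | 40 min |

| run | time / min | substrate / % | target / % |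
|---|---|---|---|
| north-east | 2.50 | 7 | 1 |
| north-east | 8.00 | 20 | 3 |
| north-east | 15.0 | 30 | 4 |
| north-east | 20.0 | 39 | 8 |
| north-east | 30.0 | 48 | 14 |
| north-east | 40.0 | 55 | 21 |
| south-east | 3.00 | 9 | 0 |
| south-east | 5.00 | 12 | 1 |
| south-east | 8.00 | 17 | 0 |
| south-east | 15.0 | 26 | 8 |
| south-east | 25.0 | 37 | 19 |
| south-east | 40.0 | 42 | 41 |
| north | 8.00 | 17 | 1 |
| north | 15.0 | 29 | 6 |
| north | 25.0 | 40 | 15 |
| north | 30.0 | 43 | 18 |
| north | 40.0 | 48 | 28 |

(scatter of a reading: 1.5 percentage points)

* part of the substrate that has reacted at 40 min
* share of the unused reagent that is free and not bound as idle adduct, at 40 min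

- a species is counted by the substrate in it: one self-condensation product counts as two
- amounts and yields of released group count idle adduct too
- steps under discussion: catalyst intermediate B <-> released group + catalyst intermediate C; 2 substrate -> self-condensation product; catalyst intermediate C -> free catalyst + target; released group -> by-product carried off; reagent + free catalyst -> catalyst intermediate A; substrate + catalyst intermediate A <-> catalyst intermediate B; reagent + released group <-> idle adduct
- percentages count the whole charge, also what has not yet gone in
- the earlier runs do not show how much of reagent is bound; that part of a forecast is a guess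

Read the last two rows of the north run, which has the catalyst charge of the flask though 30 mM of substrate: target climbs from 18% to 28% of the charge in 10.0 min while the substrate fraction averages 45.5%, and that reads as a pseudo-first-order constant of 0.0220 min⁻¹ for substrate going to target, a reading with the scatter of its rows. Read the last rows of the north-east and south-east runs the same way and scale each to the flask's catalyst, which gives 0.0209 min⁻¹ and 0.0248 min⁻¹, so take the constant as proportional to catalyst.

Multiply it by the feed time to get x = 0.879, and form the target-only remainder, the fraction of the charge still substrate at the end of a steady feed if target were the one way out, namely one minus e to the minus x, over x: 66.5%. One minus this remainder is my estimate of target for the flask, 33.5%. Interpolate the substrate left between the last north-east and south-east rows to 49.6%, so I commit to 50.4% reacted, and the difference of 16.9% of the charge is my rough estimate of self-condensation. The earlier runs do not show how much of reagent is bound, so that part stays a guess.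

The forecast says 51% reacted, 0.60 percentage points above mine, and 85% of the unused reagent free, a guess offered since “The runs show no clear reagent starvation”.

The flask gives 50.1% reacted and 92.5% free, the second 7.5 points above the forecast.

    catalyst intermediate B ⇌ released group + catalyst intermediate C (K = 0.460 M, k = 12.1 s⁻¹)
    2 substrate → self-condensation product (k = 0.0154 L mol⁻¹ s⁻¹)
    catalyst intermediate C → free catalyst + target (k = 26.8 s⁻¹)
    released group → by-product carried off (k = 5.71 × 10⁻⁴ s⁻¹)
    reagent + free catalyst → catalyst intermediate A (k = 220 L mol⁻¹ s⁻¹)
    substrate + catalyst intermediate A ⇌ catalyst intermediate B (K = 12.0 L mol⁻¹, k = 25.6 L mol⁻¹ s⁻¹)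
    reagent + released group ⇌ idle adduct, settled at all times (K = 25.0 L mol⁻¹)

The flask holds 31.8% target at 40.0 min, beside the 33.5% from the remainder, and 18.4% self-condensation product. Now take a neighbouring flask with 0.080 mM of free catalyst and everything else unchanged: scale x to 3.52, and the target-only remainder falls to 27.6%, which promises 72.4% target. That neighbouring flask holds 23.0% substrate, 5.22% self-condensation product and 71.8% target.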